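**Retrosynthetic overview**
- The target 7-allyl-6-hydroxybenzofuran is cut back (deacetylation, dehydrogenation of C2–C3, acetylation) to the racemic trans-2,3-dihydrobenzofuran-6-ol.
- Feature used: in ring A (the benzo ring) C3a and C6 are para and C6 bears the hydroxyl, so C3a–C4–C5–C6 with the 6-oxygen is read as a 4-methoxyfuran and C7–C7a as an allyl-substituted ynol ether bound through O1.
- Key disconnection: intramolecular furan/ynol ether [4+2] cycloaddition (bonds C3a–C7a and C6–C7) with opening of the oxa bridge; ring A and the dihydrofuran ring close in the same step.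
- The ynol ether comes from an (E)-dichlorovinyl ether of the anti alcohol; the alcohol from Felkin–Anh reduction of an α-furyl ketone; the ketone from a nickel-catalysed Negishi coupling of a C2-silyl-blocked, C5-zincated 3-methoxyfuran with 2-bromo-1-(3,4,5-trimethoxyphenyl)propan-1-one.
- Ring order: furan (bought) → ring A and dihydrofuran ring together (step 9) → benzofuran by dehydrogenation (step 11).

Key step: step 9

Remark: all chiral compounds are racemic; starred descriptors and SMILES show one enantiomer, and both stereocentres are removed in step 11.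

**Route**

Step 1
Reactants: 1 3-methoxyfuran
Product: 3 trimethyl(3-methoxyfuran-2-yl)silane, via 2-lithio-3-methoxyfuran 2 (not isolated)
Conditions: n-BuLi, THF, −78 → 0 °C; Me3SiCl, −78 → 25 °C
Reagents that add atoms: chlorotrimethylsilane, C[Si](C)(C)Cl
Why: Directed α-lithiation takes C2–H, the proton flanked by the ring oxygen and the methoxy group, and silylation blocks this position so that the next metalation must go to C5.

Step 2
Reactants: 4 5-bromo-1,2,3-trimethoxybenzene
Product: 6 1-(3,4,5-trimethoxyphenyl)propan-1-one, via arylmagnesium bromide 5 (not isolated)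
Conditions: Mg, THF, 40 °C; EtC(O)N(OMe)Me, 0 → 25 °C; 1 M HCl
Reagents that add atoms: N-methoxy-N-methylpropanamide, CCC(=O)N(C)OC
Why: Grignard formation and Weinreb ketone synthesis; the chelated tetrahedral adduct survives until the acid quench, so the ketone should not be attacked a second time.

Step 3
Reactants: 6 1-(3,4,5-trimethoxyphenyl)propan-1-one
Product: 7 2-bromo-1-(3,4,5-trimethoxyphenyl)propan-1-one (racemic)
Conditions: CuBr2 (2.1 equiv), EtOAc/CHCl3, reflux
Reagents that add atoms: copper dibromide CuBr2, Br[Cu]Br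
Why: α-Bromination of an aryl alkyl ketone by CuBr2 goes through the enol and should leave the electron-rich ring alone; the new stereocentre is racemic and is consumed in step 4.

Step 4
Reactants: 3 trimethyl(3-methoxyfuran-2-yl)silane; 7 2-bromo-1-(3,4,5-trimethoxyphenyl)propan-1-one
Product: 10 2-[4-methoxy-5-(trimethylsilyl)furan-2-yl]-1-(3,4,5-trimethoxyphenyl)propan-1-one (racemic), via furyllithium 8 (not isolated), via furylzinc iodide 9 (not isolated)
Conditions: n-BuLi, THF, −78 → 0 °C; ZnI2, 0 → 25 °C; then 7, NiCl2·DME (5 mol%), 2,6-bis(4,5-dihydrooxazol-2-yl)pyridine (6.5 mol%), DME/THF, −30 → 0 °C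
Reagents that add atoms: none
Why: Lithiation at the only free α-position (C5) and transmetalation give a furylzinc reagent for a nickel-catalysed Negishi arylation of the secondary α-bromo ketone, which runs through a radical oxidative addition and forms the α-stereocentre racemic.

Step 5
Reactants: 10 2-[4-methoxy-5-(trimethylsilyl)furan-2-yl]-1-(3,4,5-trimethoxyphenyl)propan-1-one
Product: 11 (1S*,2R*)-2-[4-methoxy-5-(trimethylsilyl)furan-2-yl]-1-(3,4,5-trimethoxyphenyl)propan-1-ol
Conditions: LiBH(s-Bu)3, THF, −78 °C; H2O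
Reagents that add atoms: none
Why: Felkin–Anh-controlled ketone reduction: the bulky hydride attacks anti to the furyl group with the methyl group gauche to the carbonyl oxygen, which should give mainly the (1S*,2R*) alcohol, the isomer that leads to the trans-2,3-disubstituted ring.

Step 6
Reactants: 11 (1S*,2R*)-2-[4-methoxy-5-(trimethylsilyl)furan-2-yl]-1-(3,4,5-trimethoxyphenyl)propan-1-ol
Product: 12 (1S*,2R*)-2-(4-methoxyfuran-2-yl)-1-(3,4,5-trimethoxyphenyl)propan-1-ol
Conditions: Bu4NF (1 M in wet THF), 0 → 25 °C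
Reagents that add atoms: none
Why: Fluoride-induced protodesilylation of a 2-silylfuran through a pentacoordinate silicate; the furyl anion is stabilised by the adjacent ring oxygen and methoxy group and is protonated by the water in the reagent.

Step 7
Reactants: 12 (1S*,2R*)-2-(4-methoxyfuran-2-yl)-1-(3,4,5-trimethoxyphenyl)propan-1-ol; 13 trichloroethylene
Product: 15 5-{(1S*,2R*)-1-[(E)-1,2-dichloroethenyloxy]-2-(4-methoxyfuran-2-yl)propyl}-1,2,3-trimethoxybenzene, via potassium alkoxide 14 (not isolated)
Conditions: KH (1.3 equiv), THF, 0 °C; Cl2C=CHCl, −50 → 25 °C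
Reagents that add atoms: none
Why: Dichlorovinyl ether synthesis: the potassium alkoxide adds anti to dichloroacetylene formed in the flask from trichloroethylene, and protonation gives the (E)-ether without touching the stereocentres.

Step 8
Reactants: 15 5-{(1S*,2R*)-1-[(E)-1,2-dichloroethenyloxy]-2-(4-methoxyfuran-2-yl)propyl}-1,2,3-trimethoxybenzene; 16 allyl bromide
Product: 19 5-{(1S*,2R*)-2-(4-methoxyfuran-2-yl)-1-[(pent-4-en-1-yn-1-yl)oxy]propyl}-1,2,3-trimethoxybenzene, via chloroalkynyl ether 17 (not isolated), via lithium acetylide 18 (not isolated)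
Conditions: n-BuLi (2.05 equiv), THF, −78 → −40 °C; CuI (10 mol%), allyl bromide, −40 → 0 °C; aq. NaHCO3; Et3N-deactivated alumina, ≤0 °C
Reagents that add atoms: none
Why: Ynol ether synthesis by dehydrochlorination to the chloroalkyne and chlorine–lithium exchange, then copper-catalysed allylation of the acetylide, which should give the 1,4-enyne without the base-induced propargyl–allenyl shift; the exact n-BuLi charge at −78 °C is meant to spare the furan C5–H.

Step 9
Reactants: 19 5-{(1S*,2R*)-2-(4-methoxyfuran-2-yl)-1-[(pent-4-en-1-yn-1-yl)oxy]propyl}-1,2,3-trimethoxybenzene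
Product: 21 (2S*,3S*)-7-allyl-5-methoxy-3-methyl-2-(3,4,5-trimethoxyphenyl)-2,3-dihydro-1-benzofuran-6-ol, via oxa-bridged cycloadduct 20 (not isolated)
Conditions: CH2Cl2 (0.05 M), Et3N (2 mol%), 1.5 GPa (15 kbar), 25 °C; then 1 bar, PPTS (5 mol%), 25 °C
Reagents that add atoms: none
Why: Proposed new method: the three-atom tether C3–C2–O1 holds the ynol ether over the 4-methoxyfuran so that a concerted, asynchronous [4+2] addition forms C6–C7 and C3a–C7a; the alkyne π bond that reacts lies in the plane of the forming five-membered ring and is orthogonal to the p lone pair of O1, so it is inductively activated instead of deactivated by resonance and is matched with the methoxy-raised HOMO of the furan. The closest known reaction type is the intramolecular Diels–Alder reaction of furans with tethered alkynes or ynamides that ends in opening of the oxa bridge to a fused phenol; an ynol ether has not been shown as the 2π partner. Ring A closes as the six-membered ring of the cycloaddition, and the dihydrofuran ring closes in the same event as the five-membered tether ring (exo-dig at the alkyne carbon C7a). No lasting stereocentre is set: C2 and C3 come unchanged from 19 and end up trans, and the two bridgehead centres of 20 (either furan face) vanish on aromatisation. The step needs cycloaddition to outrun the retro-ene and [3,3] fragmentations of the benzylic ynol ether to ketenes, which pressure at 25 °C should secure because only the bond-forming cycloaddition has a strongly negative activation volume, helped by the trans-disubstituted tether that pre-folds the chain. Regiochemistry is fixed by the tether, and the vinylogous ketal C3a(O)–C4=C5–OMe should ionise at C3a–O under trace acid to a cation stabilised by the 5-methoxy group, from which only the C6 bridgehead proton can be lost, so the bridge oxygen can end up only as the 6-hydroxyl.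

Step 10
Reactants: 21 (2S*,3S*)-7-allyl-5-methoxy-3-methyl-2-(3,4,5-trimethoxyphenyl)-2,3-dihydro-1-benzofuran-6-ol
Product: 22 (2S*,3S*)-7-allyl-5-methoxy-3-methyl-2-(3,4,5-trimethoxyphenyl)-2,3-dihydro-1-benzofuran-6-yl acetate
Conditions: Ac2O, pyridine, DMAP (cat.), CH2Cl2, 25 °C
Reagents that add atoms: acetic anhydride, CC(=O)OC(C)=O
Why: DMAP-catalysed O-acylation of the phenol; the acetate is meant to block quinone methide formation at the ortho allyl and para benzylic positions in step 11.

Step 11
Reactants: 22 (2S*,3S*)-7-allyl-5-methoxy-3-methyl-2-(3,4,5-trimethoxyphenyl)-2,3-dihydro-1-benzofuran-6-yl acetate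
Product: 23 7-allyl-5-methoxy-3-methyl-2-(3,4,5-trimethoxyphenyl)-1-benzofuran-6-yl acetate
Conditions: DDQ (1.3 equiv), 1,4-dioxane, 80 °C
Reagents that add atoms: none
Why: DDQ dehydrogenation: hydride abstraction from C2–H (benzylic to the trimethoxyphenyl ring and α to O1) gives an oxocarbenium ion that loses the C3 proton to the aromatic furan ring; both stereocentres are erased.

Step 12
Reactants: 23 7-allyl-5-methoxy-3-methyl-2-(3,4,5-trimethoxyphenyl)-1-benzofuran-6-yl acetate
Product: 24 7-allyl-5-methoxy-3-methyl-2-(3,4,5-trimethoxyphenyl)-1-benzofuran-6-ol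
Conditions: K2CO3 (0.2 equiv), MeOH, 0 → 25 °C
Reagents that add atoms: none
Why: Base-catalysed transesterification (methanolysis) of the aryl acetate; the benzofuran, the allyl group and the methyl ethers are inert.

**Compound list**

1 | 3-methoxyfuran | COc1ccoc1 | starting material
2 | 2-lithio-3-methoxyfuran | [Li]c1occc1OC | intermediate (not isolated)
3 | trimethyl(3-methoxyfuran-2-yl)silane | COc1ccoc1[Si](C)(C)C | intermediate
4 | 5-bromo-1,2,3-trimethoxybenzene | COc1cc(Br)cc(OC)c1OC | starting material
5 | (3,4,5-trimethoxyphenyl)magnesium bromide | COc1cc([Mg]Br)cc(OC)c1OC | intermediate (not isolated)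
6 | 1-(3,4,5-trimethoxyphenyl)propan-1-one | CCC(=O)c1cc(OC)c(OC)c(OC)c1 | intermediate
7 | 2-bromo-1-(3,4,5-trimethoxyphenyl)propan-1-one (racemic) | CC(Br)C(=O)c1cc(OC)c(OC)c(OC)c1 | intermediate
8 | [4-methoxy-5-(trimethylsilyl)furan-2-yl]lithium | [Li]c1cc(OC)c([Si](C)(C)C)o1 | intermediate (not isolated)
9 | iodo[4-methoxy-5-(trimethylsilyl)furan-2-yl]zinc | I[Zn]c1cc(OC)c([Si](C)(C)C)o1 | intermediate (not isolated)
10 | 2-[4-methoxy-5-(trimethylsilyl)furan-2-yl]-1-(3,4,5-trimethoxyphenyl)propan-1-one (racemic) | CC(C(=O)c1cc(OC)c(OC)c(OC)c1)c1cc(OC)c([Si](C)(C)C)o1 | intermediate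
11 | (1S*,2R*)-2-[4-methoxy-5-(trimethylsilyl)furan-2-yl]-1-(3,4,5-trimethoxyphenyl)propan-1-ol | O[C@H](c1cc(OC)c(OC)c(OC)c1)[C@@H](C)c1cc(OC)c([Si](C)(C)C)o1 | intermediate
12 | (1S*,2R*)-2-(4-methoxyfuran-2-yl)-1-(3,4,5-trimethoxyphenyl)propan-1-ol | O[C@H](c1cc(OC)c(OC)c(OC)c1)[C@@H](C)c1cc(OC)co1 | intermediate
13 | trichloroethylene | ClC=C(Cl)Cl | starting material
14 | potassium (1S*,2R*)-2-(4-methoxyfuran-2-yl)-1-(3,4,5-trimethoxyphenyl)propan-1-olate | [K+].[O-][C@H](c1cc(OC)c(OC)c(OC)c1)[C@@H](C)c1cc(OC)co1 | intermediate (not isolated)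
15 | 5-{(1S*,2R*)-1-[(E)-1,2-dichloroethenyloxy]-2-(4-methoxyfuran-2-yl)propyl}-1,2,3-trimethoxybenzene | Cl/C=C(Cl)\O[C@H](c1cc(OC)c(OC)c(OC)c1)[C@@H](C)c1cc(OC)co1 | intermediate
16 | allyl bromide | C=CCBr | starting material
17 | 5-{(1S*,2R*)-1-[(chloroethynyl)oxy]-2-(4-methoxyfuran-2-yl)propyl}-1,2,3-trimethoxybenzene | ClC#CO[C@H](c1cc(OC)c(OC)c(OC)c1)[C@@H](C)c1cc(OC)co1 | intermediate (not isolated)
18 | {[(1S*,2R*)-2-(4-methoxyfuran-2-yl)-1-(3,4,5-trimethoxyphenyl)propoxy]ethynyl}lithium | [Li]C#CO[C@H](c1cc(OC)c(OC)c(OC)c1)[C@@H](C)c1cc(OC)co1 | intermediate (not isolated)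
19 | 5-{(1S*,2R*)-2-(4-methoxyfuran-2-yl)-1-[(pent-4-en-1-yn-1-yl)oxy]propyl}-1,2,3-trimethoxybenzene | C=CCC#CO[C@H](c1cc(OC)c(OC)c(OC)c1)[C@@H](C)c1cc(OC)co1 | intermediate (key-step precursor)
20 | (2S*,3R*)-7-allyl-5-methoxy-3-methyl-2-(3,4,5-trimethoxyphenyl)-2,3,3a,6-tetrahydro-3a,6-epoxy-1-benzofuran (trans at C2/C3; bridge on either face, C3a/C6 not defined) | C=CCC1=C2O[C@H](c4cc(OC)c(OC)c(OC)c4)[C@@H](C)C23OC1C(OC)=C3 | intermediate (not isolated)
21 | (2S*,3S*)-7-allyl-5-methoxy-3-methyl-2-(3,4,5-trimethoxyphenyl)-2,3-dihydro-1-benzofuran-6-ol (trans) | C=CCc1c(O)c(OC)cc2c1O[C@H](c1cc(OC)c(OC)c(OC)c1)[C@H]2C | intermediate (key-step product)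
22 | (2S*,3S*)-7-allyl-5-methoxy-3-methyl-2-(3,4,5-trimethoxyphenyl)-2,3-dihydro-1-benzofuran-6-yl acetate | C=CCc1c(OC(C)=O)c(OC)cc2c1O[C@H](c1cc(OC)c(OC)c(OC)c1)[C@H]2C | intermediate
23 | 7-allyl-5-methoxy-3-methyl-2-(3,4,5-trimethoxyphenyl)-1-benzofuran-6-yl acetate | C=CCc1c(OC(C)=O)c(OC)cc2c(C)c(-c3cc(OC)c(OC)c(OC)c3)oc12 | intermediate
24 | 7-allyl-5-methoxy-3-methyl-2-(3,4,5-trimethoxyphenyl)-1-benzofuran-6-ol | C=CCc1c(O)c(OC)cc2c(C)c(-c3cc(OC)c(OC)c(OC)c3)oc12 | target

**Step count**

Total steps: 12. Longest linear sequence: 11 steps (4 → 24 through steps 2 to 12); the furan branch (1 → 24) has 10.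

**Steps most likely to fail**

1. Step 9 (Proposed new method).
Process: retro-ene loss of the alkene or a [3,3] shift of the benzylic ynol ether onto the aryl ring may consume 19 as ketenes before the cycloaddition occurs. The oxa bridge may also ionise at C6–O and lead to rearranged dienones.
Fallback with known chemistry, setting out from 4 and 16 and coming back at 21: the dihydrobenzofuran is built by an oxidative phenol–alkene [3+2] coupling and the allyl group is moved to C7 by an aromatic Claisen rearrangement. Purchased isovanillin is O-allylated with 16 (K2CO3, DMF) to 3-(allyloxy)-4-methoxybenzaldehyde F1. Baeyer–Villiger oxidation (mCPBA, CH2Cl2, 0 °C; the electron-rich aldehyde should react before the terminal alkene) gives 3-(allyloxy)-4-methoxyphenyl formate F2, which K2CO3 in MeOH cleaves to 3-(allyloxy)-4-methoxyphenol F3. Suzuki–Miyaura coupling of 4 with (E)-prop-1-enylboronic acid pinacol ester (PdCl2(dppf), K2CO3, dioxane/H2O, 80 °C) gives 1,2,3-trimethoxy-5-[(E)-prop-1-enyl]benzene F4. Oxidation of F3 with PhI(OAc)2 in hexafluoroisopropanol at 0 °C in the presence of F4 should give, by attack of the alkene at the unhindered ortho carbon of the phenoxonium ion and closure of the phenol oxygen onto the benzylic cation, (2S*,3S*)-6-(allyloxy)-5-methoxy-3-methyl-2-(3,4,5-trimethoxyphenyl)-2,3-dihydro-1-benzofuran F5. Heating F5 in N,N-diethylaniline at 190 °C should shift the allyl group to C7, the only free ortho position, and give 21.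

2. Step 8.
Process: the hard lithium acetylide may isomerise the 1,4-enyne to allenes, excess n-BuLi may metalate the furan C5–H, and the ynol ether may hydrate or fragment during isolation.
Fallback, setting out from 15 and coming back at 19: the sp–sp3 bond is made by a neutral palladium-catalysed coupling instead of an alkylation. 15 is taken through 17 to 18 as in step 8, and 18 is quenched with Bu3SnCl (−78 → 0 °C) to tributyl{[(1S*,2R*)-2-(4-methoxyfuran-2-yl)-1-(3,4,5-trimethoxyphenyl)propoxy]ethynyl}stannane F6, which can be purified on basic alumina. Stille coupling of F6 with 16 (Pd(PPh3)4, THF, 25 °C) should give 19.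

3. Step 11.
Process: DDQ may abstract hydride from the allylic and benzylic CH2 of the 7-allyl group in competition with C2–H, leading to cinnamyl-type oxidation products.
Fallback, setting out from 15 and coming back at 24: the allyl group is kept on oxygen during the oxidation and moved to C7 afterwards. 15 is taken through 17 to 18 as in step 8, and 18 is quenched with MeOH to 5-{(1S*,2R*)-1-(ethynyloxy)-2-(4-methoxyfuran-2-yl)propyl}-1,2,3-trimethoxybenzene F7. The cycloaddition conditions of step 9 should give, through the oxa-bridged cycloadduct F8, (2S*,3S*)-5-methoxy-3-methyl-2-(3,4,5-trimethoxyphenyl)-2,3-dihydro-1-benzofuran-6-ol F9. O-Allylation with 16 (K2CO3, acetone) gives the allyl ether F5 already met in the fallback for step 9. DDQ (dioxane, 80 °C) then meets only an allyl aryl ether, which is far less hydridic, and should give 6-(allyloxy)-5-methoxy-3-methyl-2-(3,4,5-trimethoxyphenyl)-1-benzofuran F10. Claisen rearrangement of F10 (N,N-diethylaniline, 190 °C) to the only free ortho position C7 should give 24 directly.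

**Further compounds**

F1 | step 9 | 3-(allyloxy)-4-methoxybenzaldehyde | C=CCOc1cc(C=O)ccc1OC
F2 | step 9 | 3-(allyloxy)-4-methoxyphenyl formate | C=CCOc1cc(OC=O)ccc1OC
F3 | step 9 | 3-(allyloxy)-4-methoxyphenol | C=CCOc1cc(O)ccc1OC
F4 | step 9 | 1,2,3-trimethoxy-5-[(E)-prop-1-enyl]benzene | C/C=C/c1cc(OC)c(OC)c(OC)c1
F5 | step 9 | (2S*,3S*)-6-(allyloxy)-5-methoxy-3-methyl-2-(3,4,5-trimethoxyphenyl)-2,3-dihydro-1-benzofuran | COc1cc2c(cc1OCC=C)O[C@H](c1cc(OC)c(OC)c(OC)c1)[C@H]2C
F6 | step 8 | tributyl{[(1S*,2R*)-2-(4-methoxyfuran-2-yl)-1-(3,4,5-trimethoxyphenyl)propoxy]ethynyl}stannane | CCCC[Sn](CCCC)(CCCC)C#CO[C@H](c1cc(OC)c(OC)c(OC)c1)[C@@H](C)c1cc(OC)co1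
F7 | step 11 | 5-{(1S*,2R*)-1-(ethynyloxy)-2-(4-methoxyfuran-2-yl)propyl}-1,2,3-trimethoxybenzene | C#CO[C@H](c1cc(OC)c(OC)c(OC)c1)[C@@H](C)c1cc(OC)co1
F8 | step 11 | (2S*,3R*)-5-methoxy-3-methyl-2-(3,4,5-trimethoxyphenyl)-2,3,3a,6-tetrahydro-3a,6-epoxy-1-benzofuran (bridge on either face) | C1=C2O[C@H](c4cc(OC)c(OC)c(OC)c4)[C@@H](C)C23OC1C(OC)=C3
F9 | step 11 | (2S*,3S*)-5-methoxy-3-methyl-2-(3,4,5-trimethoxyphenyl)-2,3-dihydro-1-benzofuran-6-ol | COc1cc2c(cc1O)O[C@H](c1cc(OC)c(OC)c(OC)c1)[C@H]2C
F10 | step 11 | 6-(allyloxy)-5-methoxy-3-methyl-2-(3,4,5-trimethoxyphenyl)-1-benzofuran | C=CCOc1cc2oc(-c3cc(OC)c(OC)c(OC)c3)c(C)c2cc1OC
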